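**Plan**

- Retrosynthesis: the two enolic C–OH and the two C=O groups are traced back to four aryl methyl ethers; then the side chain is cut between its third and fourth carbon counted from the ring; then the ring–chain bond is cut.
- Enabling feature: the chain-bearing ring carbon lies between two oxygen-bearing ring carbons (C2–OH and C4=O of the quinone ring). In the tetramethyl ether of the reduced ring this is the doubly ortho-activated C–H, so a three-carbon allyl handle can be placed there, and its terminal alkene carbon is exactly chain C3.
- Forward: tetramethoxybenzene 1 is lithiated and allylated with 2 (via 3) to give 4. Anti-Markovnikov hydroboration puts boron on chain C3, and a Pd-catalysed alkyl–alkyl Suzuki coupling with 1-bromotridecane 5 (via 6) joins C3 to C4, completing the C16 chain in 7. Ce(IV) oxidation gives quinone 8, and hydrolysis of its two vinylogous esters gives target 9.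
- No ring is built: the benzene ring of 1 becomes the quinone ring. The target has no stereocentre and no stereogenic double bond, so no stereocontrol is needed.
- Helpers: boron (activating group, lost in the coupling itself) and four O-methyl groups that hold the ring at the hydroquinone ether level, inert to borane and Pd(0) (removed in steps 3 and 4).

Key step: step 2

Remark: the target is achiral, and all three starting materials are taken as purchasable.

**Step 1**
Reactants: 1 1,2,4,5-tetramethoxybenzene; 2 allyl bromide
Product: 4 3-allyl-1,2,4,5-tetramethoxybenzene, via aryllithium 3 (not isolated)
Conditions: n-BuLi (1.0 equiv), THF, 0 °C → rt; then 2, −78 °C → rt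
Reagents that add atoms: n-butyllithium, CCCC[Li] (its lithium stands in 3 only; no atom of it remains in 4)
Why: Directed ortho-lithiation removes a ring hydrogen flanked by two methoxy-bearing carbons (the two such positions of 1 are equivalent), and the resulting aryllithium 3 is C-alkylated by allyl bromide in an SN2/SN2' substitution that gives the same product either way; no stereocentre is formed.

**Step 2**
Reactants: 4 3-allyl-1,2,4,5-tetramethoxybenzene; 5 1-bromotridecane
Product: 7 3-hexadecyl-1,2,4,5-tetramethoxybenzene, via alkylborane 6 (not isolated)
Conditions: 9-BBN, THF, 0 °C → rt; then 5, Pd(OAc)2 (4 mol %), PCy3 (8 mol %), K3PO4·H2O, THF, rt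
Reagents that add atoms: 9-borabicyclo[3.3.1]nonane (9-BBN), B1C2CCCC1CCC2 (its boron unit stands in 6 only; only one hydrogen of it remains in 7)
Why: 9-BBN adds H–B across the monosubstituted alkene of 4 through a four-centre transition state in the anti-Markovnikov sense, so boron ends on the terminal carbon, which is the third chain carbon counted from the ring, and gives the B-alkyl-9-BBN 6. The phosphate hydrate converts 6 into a hydroxyborate, Pd(0)/PCy3 inserts into the C–Br bond of 5 by an SN2-type oxidative addition, the primary alkyl group passes from boron to palladium, and reductive elimination forms the C(sp3)–C(sp3) bond between the former alkene terminus and C1 of the tridecyl unit. The closest known reaction type is the room-temperature B-alkyl Suzuki–Miyaura coupling of 9-BBN adducts of terminal alkenes with primary alkyl bromides that carry β-hydrogens. No ring is closed and no stereocentre is formed. The step needs three selectivities: terminal hydroboration, secured by the bulk of 9-BBN at an unhindered terminal alkene whose internal carbon is further shielded by the two ortho-methoxy groups; transfer of the primary alkyl group in preference to the two secondary B–C bonds of the bicycle; and coupling in preference to β-hydride elimination of the alkylpalladium intermediates, secured by the bulky, electron-rich PCy3 ligand.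

**Step 3**
Reactants: 7 3-hexadecyl-1,2,4,5-tetramethoxybenzene
Product: 8 3-hexadecyl-2,5-dimethoxy-1,4-benzoquinone
Conditions: CAN (2.5 equiv), MeCN–H2O–CH2Cl2, 0 °C
Reagents that add atoms: water, O
Why: Ceric ammonium nitrate oxidative demethylation of a para-dimethoxyarene: two one-electron oxidations with attack of water at two para methoxy-bearing ring carbons and loss of two molecules of methanol should give the p-quinone, and both para pairs of methoxy groups of 7 lead to the same quinone 8.

**Step 4**
Reactants: 8 3-hexadecyl-2,5-dimethoxy-1,4-benzoquinone
Product: 9 3-hexadecyl-2,5-dihydroxy-1,4-benzoquinone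
Conditions: 2 M NaOH, EtOH, reflux; then 2 M HCl
Reagents that add atoms: sodium hydroxide, [Na+].[OH-]
Why: Each methoxy group of 8 sits on the β-carbon of a quinone enone and is therefore a vinylogous methyl ester, so hydroxide adds at that ring carbon and expels methoxide (addition–elimination hydrolysis), and acidification of the resulting bis-enolate should give the dihydroxyquinone 9.

**Compound list**

1 | 1,2,4,5-tetramethoxybenzene | COc1cc(OC)c(OC)cc1OC | starting material
2 | allyl bromide (3-bromoprop-1-ene) | C=CCBr | starting material
3 | (2,3,5,6-tetramethoxyphenyl)lithium | COc1cc(OC)c(OC)c([Li])c1OC | intermediate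
4 | 3-allyl-1,2,4,5-tetramethoxybenzene | COc1cc(OC)c(OC)c(CC=C)c1OC | intermediate
5 | 1-bromotridecane | CCCCCCCCCCCCCBr | starting material
6 | 9-[3-(2,3,5,6-tetramethoxyphenyl)propyl]-9-borabicyclo[3.3.1]nonane | COc1cc(OC)c(OC)c(CCCB2C3CCCC2CCC3)c1OC | intermediate
7 | 3-hexadecyl-1,2,4,5-tetramethoxybenzene | COc1cc(OC)c(OC)c(CCCCCCCCCCCCCCCC)c1OC | intermediate
8 | 3-hexadecyl-2,5-dimethoxy-1,4-benzoquinone | CCCCCCCCCCCCCCCCC1=C(OC)C(=O)C=C(OC)C1=O | intermediate
9 | 3-hexadecyl-2,5-dihydroxy-1,4-benzoquinone | CCCCCCCCCCCCCCCCC1=C(O)C(=O)C=C(O)C1=O | target

**Summary**

Total step count: 4. Longest linear sequence: 4 steps (1 → 4 → 7 → 8 → 9); 1-bromotridecane 5 enters directly in step 2.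

**Steps most likely to fail**

Step 2. The alkyl–alkyl coupling may be eroded by β-hydride elimination or reduction at the tridecylpalladium stage, by protodeboronation of the borane on the wet base, or by sluggish transmetalation. The fallback reverses the polarity of the two partners and sets out from 1. Compound 1 is lithiated to 3 as in step 1 and alkylated with an excess of 1,3-dibromopropane (THF, −78 °C → rt) to give 3-(3-bromopropyl)-1,2,4,5-tetramethoxybenzene F1. Separately, 5 is converted with magnesium in THF into tridecylmagnesium bromide F2. F1 and F2 are joined by a copper-catalysed Grignard–alkyl bromide coupling (Li2CuCl4 cat., THF, −20 °C → rt), which forms the same chain bond and comes back to the route at 7.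

Step 3. The Ce(IV) oxidation may go astray through demethylation across an ortho pair of methoxy groups, oxidative dimerisation of the arene radical cation, or attack at the benzylic CH2 of the chain. The fallback changes the order of unmasking and sets out from 7. All four methyl ethers are cleaved with BBr3 (CH2Cl2, −78 °C → rt) to give 3-hexadecylbenzene-1,2,4,5-tetrol F3. This electron-rich tetrol should be oxidised by air (O2, EtOAc/aq. NaHCO3, then acidification) directly to the dihydroxyquinone. The fallback comes back at 9 and bypasses 8 and step 4.

Step 4. The hydrolysis may stall after the first methoxy group, because the mono-enolate is a poorer acceptor and the C16 chain lowers solubility in aqueous ethanol, or the product may degrade on prolonged heating in base under air. The fallback sets out from 8 and cleaves the O–CH3 bonds instead of the ring C–O bonds. BCl3 (CH2Cl2, −78 → 0 °C) should chelate between each quinone carbonyl and the neighbouring methoxy oxygen and let chloride attack the methyl group in an SN2 dealkylation. Aqueous work-up then returns the route at 9. This fallback makes no new compound (F0).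

**Further compounds**

F1 | step 2 | 3-(3-bromopropyl)-1,2,4,5-tetramethoxybenzene | COc1cc(OC)c(OC)c(CCCBr)c1OC
F2 | step 2 | tridecylmagnesium bromide | CCCCCCCCCCCCC[Mg]Br
F3 | step 3 | 3-hexadecylbenzene-1,2,4,5-tetrol | CCCCCCCCCCCCCCCCc1c(O)c(O)cc(O)c1O
F0 | step 4 | none | none
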